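**Plan**

1. Cuts (labdane numbering, primed atoms for the butenolide): the C4'=C15 alkene comes from water loss at a C4' hemiketal. The butenolide ring (O1', C1'=O, C2'–H, C3'–CH3, C4') is an oxidised furan whose α-carbons are C1' and C4', so it is unmasked from a 2-silylfuran (silicon on C1') with singlet oxygen.
2. Further cuts: C15–C4' (allylic bromide plus furylzinc), C13=C14 (HWE on a C13 methyl ketone), the C18 acid with O6 (an 18,6α-lactone grown from the 4α-methyl group), and C8–OH (from the 8(17) alkene).
3. Forward, decalin part: larixol → ring B hydration (epoxide, hydride) → side chain cut to the methyl ketone → O8 acetylated → C18 oxidised via the 6α-alkoxy radical (ether, then lactone) → chain rebuilt to the E-allylic bromide.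
4. Forward, furan part and end: 3-methylfuran-2-carboxylic acid → bromination, decarboxylation, silylation; then coupling, hydrolysis, photooxygenation, dehydration.
5. Stereochemistry: C5, C6, C9, C10 are those of larixol; C8 comes from α-face epoxidation; C4 from the reach of the 6α-O radical (only the equatorial 4α-methyl); 13E from the HWE step and chromatography; the Z ylidene is thermodynamic. No ring is built; the decalin is carried through.

Key step: step 16

Assumption: the free γ-hydroxy acid (6α-OH with the C18 acid) is taken to be isolable without closing back to the 18,6α-lactone, as the target itself is such a hydroxy acid.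

**Route**

Step 1
Reactants: 1 larixol
Product: 2 8α,17-epoxylabd-14-ene-6α,13-diol
Conditions: mCPBA, NaHCO3, CH2Cl2, 0 °C
Reagents that add atoms: 3-chloroperbenzoic acid (mCPBA), OOC(=O)c1cccc(Cl)c1
Why: In this Prilezhaev epoxidation the electron-rich 1,1-disubstituted C8=C17 bond should react well before the vinyl group, and the peracid should approach from the α face, away from the axial C10 methyl, which places oxygen α (equatorial) on C8 and C17 β, while the buffer keeps the 13-hydroxyl from opening the epoxide.

Step 2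
Reactants: 2 8α,17-epoxylabd-14-ene-6α,13-diol
Product: 3 labd-14-ene-6α,8α,13-triol
Conditions: LiAlH4, THF, 0 °C to reflux; H2O/NaOH work-up
Reagents that add atoms: none
Why: Hydride opens the spiro-epoxide by SN2 attack at the unhindered C17 methylene, so the C8–O bond keeps its α configuration and C17 becomes the axial 8β-methyl group.

Step 3
Reactants: 3 labd-14-ene-6α,8α,13-triol
Product: 4 6α,8α-dihydroxy-14,15-dinorlabdan-13-one
Conditions: KMnO4, acetone/H2O, 0 °C to rt
Reagents that add atoms: none
Why: Permanganate cleavage of a tertiary vinyl carbinol, as used on sclareol-type side chains, removes C14 and C15 and leaves C13 as the methyl ketone, while the hindered ring hydroxyls should survive the cold medium and no stereocenter is touched.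

Step 4
Reactants: 4 6α,8α-dihydroxy-14,15-dinorlabdan-13-one
Product: 6 8α-acetoxy-6α-hydroxy-14,15-dinorlabdan-13-one, via diacetate 5 (not isolated)
Conditions: AcCl, PhNMe2, CH2Cl2, rt; aqueous wash; then K2CO3 (cat.), MeOH, 0 °C to rt
Reagents that add atoms: acetyl chloride, CC(=O)Cl
Why: Exhaustive acylation (the classical system for hindered tertiary labdane alcohols) followed by methanolysis, in which the secondary 6-acetate should go well before the tertiary 8-acetate, leaves O8 masked so that it can neither form an alkoxy radical in step 5 nor close onto C13 in step 6.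

Step 5
Reactants: 6 8α-acetoxy-6α-hydroxy-14,15-dinorlabdan-13-one
Product: 9 8α-acetoxy-6α,18-epoxy-14,15-dinorlabdan-13-one, via hypoiodite 7 (not isolated), via iodo alcohol 8 (not isolated)
Conditions: PhI(OAc)2, I2, cyclohexane, hν (tungsten lamp), 40 °C
Reagents that add atoms: none
Why: In this hypoiodite reaction the 6α-alkoxy radical abstracts hydrogen through a six-membered transition state from the only methyl group within reach, the equatorial 4α-methyl C18 held peri to O6 across C5, and the resulting C18 iodide closes onto O6 (5-exo-tet), so C4 becomes a stereocenter with the oxidised carbon α.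

Step 6
Reactants: 9 8α-acetoxy-6α,18-epoxy-14,15-dinorlabdan-13-one
Product: 10 8α-acetoxy-13-oxo-14,15-dinorlabdan-18,6α-olide
Conditions: RuCl3·xH2O (cat.), NaIO4, EtOAc/MeCN/H2O, rt
Reagents that add atoms: sodium periodate NaIO4 (its oxygen reaches C18 through RuO4), [Na+].[O-]I(=O)(=O)=O
Why: RuO4 oxidation of a cyclic ether to a lactone should take the C18 methylene next to oxygen in preference to the hindered C6 methine, and with O8 acetylated the ketone cannot form the cyclic enol ether that RuO4 would cleave.

Step 7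
Reactants: 10 8α-acetoxy-13-oxo-14,15-dinorlabdan-18,6α-olide; 11 allyl diethylphosphonoacetate
Product: 13 allyl (13E)-8α-acetoxylabd-13-en-18,6α-olid-15-oate, via phosphonate carbanion 12 (not isolated)
Conditions: NaH, THF, 0 °C; then 10, rt to 50 °C; chromatography
Reagents that add atoms: none
Why: Horner–Wadsworth–Emmons olefination of the methyl ketone with a stabilised phosphonate anion should favour the E enoate (ester trans to the C12 chain) with the minor Z isomer removed on silica, and the allyl ester is chosen because it can be taken off later without hydride or hydroxide.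

Step 8
Reactants: 13 allyl (13E)-8α-acetoxylabd-13-en-18,6α-olid-15-oate
Product: 14 (13E)-8α-acetoxylabd-13-en-18,6α-olid-15-oic acid
Conditions: Pd(PPh3)4 (cat.), morpholine, THF, rt
Reagents that add atoms: none
Why: In this Tsuji–Trost deallylation zerovalent palladium ionises the allyl ester to a π-allyl complex that morpholine captures, which frees the enoic acid under neutral conditions that leave lactone, acetate and alkene geometry alone.

Step 9
Reactants: 14 (13E)-8α-acetoxylabd-13-en-18,6α-olid-15-oic acid
Product: 16 (13E)-8α-acetoxy-15-hydroxylabd-13-en-18,6α-olide, via mixed anhydride 15 (not isolated)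
Conditions: i-BuOCOCl, N-methylmorpholine, THF, −15 °C; then NaBH4, H2O, 0 °C
Reagents that add atoms: none
Why: Borohydride reduction of a mixed carbonic anhydride reduces only the activated acyl group, so the hindered lactone and the acetate should remain, and the β,β-disubstituted alkene should resist conjugate reduction and keep its E geometry.

Step 10
Reactants: 16 (13E)-8α-acetoxy-15-hydroxylabd-13-en-18,6α-olide
Product: 17 (13E)-8α-acetoxy-15-bromolabd-13-en-18,6α-olide
Conditions: CBr4, PPh3, CH2Cl2, 0 °C
Reagents that add atoms: carbon tetrabromide, BrC(Br)(Br)Br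
Why: The Appel reaction turns the primary allylic alcohol into the bromide by SN2 displacement at C15 under neutral conditions, which should preserve the 13E alkene, and the crude bromide is used at once.

Step 11
Reactants: 18 3-methylfuran-2-carboxylic acid
Product: 19 5-bromo-3-methylfuran-2-carboxylic acid
Conditions: Br2, AcOH, rt to 40 °C
Reagents that add atoms: bromine, BrBr
Why: Electrophilic aromatic bromination takes the only free α-position of the furan (C5), a halogen route chosen because amide bases deprotonate this acid at the 3-methyl group and not at C5.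

Step 12
Reactants: 19 5-bromo-3-methylfuran-2-carboxylic acid
Product: 20 2-bromo-4-methylfuran
Conditions: Ag2CO3 (cat.), AcOH (cat.), DMSO, 120 °C
Reagents that add atoms: none
Why: Silver-catalysed protodecarboxylation of a heteroaromatic α-carboxylic acid extrudes CO2 from the silver carboxylate and protonates the furyl–silver species, a process that should leave the C–Br bond intact.

Step 13
Reactants: 20 2-bromo-4-methylfuran; 21 chlorotrimethylsilane
Product: 23 4-methyl-2-(trimethylsilyl)furan, via lithiofuran 22 (not isolated)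
Conditions: n-BuLi, Et2O, −78 °C; then TMSCl, −78 °C to rt
Reagents that add atoms: none
Why: Bromine–lithium exchange is fast and site-specific at −78 °C, and silylation of the furyllithium puts silicon on the α-carbon remote from the methyl group, the future C1'.

Step 14
Reactants: 23 4-methyl-2-(trimethylsilyl)furan; 17 (13E)-8α-acetoxy-15-bromolabd-13-en-18,6α-olide
Product: 26 (13E)-8α-acetoxy-15-[3-methyl-5-(trimethylsilyl)furan-2-yl]labd-13-en-18,6α-olide, via furyllithium 24 (not isolated), via furylzinc chloride 25 (not isolated)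
Conditions: n-BuLi, THF, 0 °C; ZnCl2, 0 °C; then 17, Pd(PPh3)4 (cat.), THF, 0 °C to rt
Reagents that add atoms: none
Why: Lithiation can occur only at the one remaining α-position (next to the methyl group), and Negishi coupling of the derived zinc reagent with the allylic bromide should join C4' to the primary carbon C15 with retention of the E alkene, the organozinc being too mild to attack lactone or acetate.

Step 15
Reactants: 26 (13E)-8α-acetoxy-15-[3-methyl-5-(trimethylsilyl)furan-2-yl]labd-13-en-18,6α-olide
Product: 27 (13E)-6α,8α-dihydroxy-15-[3-methyl-5-(trimethylsilyl)furan-2-yl]labd-13-en-18-oic acid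
Conditions: LiOH·H2O, THF/MeOH/H2O, 40 °C; then 0.5 M HCl to pH 5, 0 °C
Reagents that add atoms: lithium hydroxide, [Li+].[OH-]
Why: Saponification opens the lactone at the C18 acyl carbon and cleaves the tertiary acetate at its acyl carbon, so C6 and C8 keep their configurations, and the furyl–silicon bond should withstand hydroxide at this temperature and the brief cold acidification.

Step 16
Reactants: 27 (13E)-6α,8α-dihydroxy-15-[3-methyl-5-(trimethylsilyl)furan-2-yl]labd-13-en-18-oic acid; 28 dioxygen
Product: 31 (13E)-6α,8α-dihydroxy-15-(2-hydroxy-3-methyl-5-oxo-2,5-dihydrofuran-2-yl)labd-13-en-18-oic acid (both C4' epimers), via endoperoxide 29 (not isolated), via silyl ester 30 (not isolated)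
Conditions: O2, tetraphenylporphyrin (cat.), visible light, CH2Cl2/MeOH, −78 °C, short irradiation
Reagents that add atoms: none
Why: Sensitised singlet oxygen adds suprafacially across C1' and C4' of the furan diene in a [4+2] cycloaddition to give the 2,3,7-trioxabicyclo[2.2.1]heptene 29; silicon then shifts from C1' to the adjacent peroxide oxygen as the O–O bond breaks, so C1' becomes the carboxyl carbon of silyl ester 30 and C4' a ketone, and methanolysis frees the acid, which closes onto the C4' ketone (5-exo-trig) as the hydroxybutenolide. The closest known reaction type is the regiospecific photooxygenation of 2-trimethylsilylfurans to γ-hydroxybutenolides. No new ring results overall, since the bicyclic peroxide is transient and the five-membered lactone takes the place of the furan. The new stereocenter C4' is not controlled and need not be, because both epimers lose water to the same alkene in step 17. Regiochemistry (carbonyl at C1', hydroxyl at C4') is secured by silicon on C1', and selectivity over an ene reaction at the trisubstituted C13=C14 alkene by the much faster cycloaddition of the electron-rich furan at −78 °C.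

Step 17
Reactants: 31 (13E)-6α,8α-dihydroxy-15-(2-hydroxy-3-methyl-5-oxo-2,5-dihydrofuran-2-yl)labd-13-en-18-oic acid
Product: 32 (13E)-6α,8α-dihydroxy-15-[(Z)-3-methyl-5-oxofuran-2(5H)-ylidene]labd-13-en-18-oic acid (target)
Conditions: p-TsOH·H2O (cat.), benzene, 4 Å molecular sieves, rt
Reagents that add atoms: none
Why: In this acid-catalysed dehydration the C4' hemiketal hydroxyl ionises far more readily than the tertiary C8 alcohol, loss of the allylic C15 proton gives the dienyl lactone from either epimer, and reversible protonation should settle the C4'=C15 bond in the Z geometry, with C14 syn to the ring oxygen and away from the 3'-methyl group.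

**Compound list**

1 | larixol, labda-8(17),14-diene-6α,13-diol | C=C[C@@](C)(O)CC[C@@H]1[C@@]2(C)CCCC(C)(C)[C@@H]2[C@@H](O)CC1=C | starting material
2 | 8α,17-epoxylabd-14-ene-6α,13-diol (epoxide oxygen α on C8) | C=C[C@@](C)(O)CC[C@@H]1[C@@]2(C)CCCC(C)(C)[C@@H]2[C@@H](O)C[C@@]1(C3)O3 | intermediate
3 | labd-14-ene-6α,8α,13-triol | C=C[C@@](C)(O)CC[C@@H]1[C@@]2(C)CCCC(C)(C)[C@@H]2[C@@H](O)C[C@@]1(C)O | intermediate
4 | 6α,8α-dihydroxy-14,15-dinorlabdan-13-one | CC(=O)CC[C@@H]1[C@@]2(C)CCCC(C)(C)[C@@H]2[C@@H](O)C[C@@]1(C)O | intermediate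
5 | 6α,8α-diacetoxy-14,15-dinorlabdan-13-one (not isolated) | CC(=O)CC[C@@H]1[C@@]2(C)CCCC(C)(C)[C@@H]2[C@@H](OC(C)=O)C[C@@]1(C)OC(C)=O | intermediate
6 | 8α-acetoxy-6α-hydroxy-14,15-dinorlabdan-13-one | CC(=O)CC[C@@H]1[C@@]2(C)CCCC(C)(C)[C@@H]2[C@@H](O)C[C@@]1(C)OC(C)=O | intermediate
7 | 6α-hypoiodite of 6 (not isolated) | CC(=O)CC[C@@H]1[C@@]2(C)CCCC(C)(C)[C@@H]2[C@@H](OI)C[C@@]1(C)OC(C)=O | intermediate
8 | 8α-acetoxy-6α-hydroxy-18-iodo-14,15-dinorlabdan-13-one (not isolated) | CC(=O)CC[C@@H]1[C@@]2(C)CCC[C@@](C)(CI)[C@@H]2[C@@H](O)C[C@@]1(C)OC(C)=O | intermediate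
9 | 8α-acetoxy-6α,18-epoxy-14,15-dinorlabdan-13-one | CC(=O)CC[C@@H]1[C@@]2(C)CCC[C@@](C)(C3)[C@@H]2[C@@H](O3)C[C@@]1(C)OC(C)=O | intermediate
10 | 8α-acetoxy-13-oxo-14,15-dinorlabdan-18,6α-olide | CC(=O)CC[C@@H]1[C@@]2(C)CCC[C@@](C)(C3=O)[C@@H]2[C@@H](O3)C[C@@]1(C)OC(C)=O | intermediate
11 | allyl diethylphosphonoacetate | C=CCOC(=O)CP(=O)(OCC)OCC | starting material
12 | sodium salt of the carbanion of 11 (not isolated) | C=CCOC(=O)[CH-]P(=O)(OCC)OCC.[Na+] | intermediate
13 | allyl (13E)-8α-acetoxylabd-13-en-18,6α-olid-15-oate | C=CCOC(=O)/C=C(\C)CC[C@@H]1[C@@]2(C)CCC[C@@](C)(C3=O)[C@@H]2[C@@H](O3)C[C@@]1(C)OC(C)=O | intermediate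
14 | (13E)-8α-acetoxylabd-13-en-18,6α-olid-15-oic acid | OC(=O)/C=C(\C)CC[C@@H]1[C@@]2(C)CCC[C@@](C)(C3=O)[C@@H]2[C@@H](O3)C[C@@]1(C)OC(C)=O | intermediate
15 | isobutyl carbonic mixed anhydride of 14 (not isolated) | CC(C)COC(=O)OC(=O)/C=C(\C)CC[C@@H]1[C@@]2(C)CCC[C@@](C)(C3=O)[C@@H]2[C@@H](O3)C[C@@]1(C)OC(C)=O | intermediate
16 | (13E)-8α-acetoxy-15-hydroxylabd-13-en-18,6α-olide | OC/C=C(\C)CC[C@@H]1[C@@]2(C)CCC[C@@](C)(C3=O)[C@@H]2[C@@H](O3)C[C@@]1(C)OC(C)=O | intermediate
17 | (13E)-8α-acetoxy-15-bromolabd-13-en-18,6α-olide | BrC/C=C(\C)CC[C@@H]1[C@@]2(C)CCC[C@@](C)(C3=O)[C@@H]2[C@@H](O3)C[C@@]1(C)OC(C)=O | intermediate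
18 | 3-methylfuran-2-carboxylic acid | Cc1ccoc1C(=O)O | starting material
19 | 5-bromo-3-methylfuran-2-carboxylic acid | Cc1cc(Br)oc1C(=O)O | intermediate
20 | 2-bromo-4-methylfuran | Cc1coc(Br)c1 | intermediate
21 | chlorotrimethylsilane | C[Si](C)(C)Cl | starting material
22 | (4-methylfuran-2-yl)lithium (not isolated) | Cc1coc([Li])c1 | intermediate
23 | 4-methyl-2-(trimethylsilyl)furan | Cc1coc(c1)[Si](C)(C)C | intermediate
24 | [3-methyl-5-(trimethylsilyl)furan-2-yl]lithium (not isolated) | Cc1cc(oc1[Li])[Si](C)(C)C | intermediate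
25 | [3-methyl-5-(trimethylsilyl)furan-2-yl]zinc chloride (not isolated) | Cc1cc(oc1[Zn]Cl)[Si](C)(C)C | intermediate
26 | (13E)-8α-acetoxy-15-[3-methyl-5-(trimethylsilyl)furan-2-yl]labd-13-en-18,6α-olide | C[Si](C)(C)c3cc(C)c(o3)C/C=C(\C)CC[C@@H]1[C@@]2(C)CCC[C@@](C)(C4=O)[C@@H]2[C@@H](O4)C[C@@]1(C)OC(C)=O | intermediate
27 | (13E)-6α,8α-dihydroxy-15-[3-methyl-5-(trimethylsilyl)furan-2-yl]labd-13-en-18-oic acid | C[Si](C)(C)c3cc(C)c(o3)C/C=C(\C)CC[C@@H]1[C@@]2(C)CCC[C@@](C)(C(=O)O)[C@@H]2[C@@H](O)C[C@@]1(C)O | intermediate
28 | dioxygen | O=O | starting material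
29 | furan endoperoxide of 27, a 2,3,7-trioxabicyclo[2.2.1]hept-5-ene with silicon on C1' (not isolated) | C[Si](C)(C)C34OOC(C/C=C(\C)CC[C@@H]1[C@@]2(C)CCC[C@@](C)(C(=O)O)[C@@H]2[C@@H](O)C[C@@]1(C)O)(O3)C(C)=C4 | intermediate
30 | trimethylsilyl (Z)-4-oxo-2-enoate from 29: C1' silyl ester, C4' ketone (not isolated) | C[Si](C)(C)OC(=O)/C=C(/C)C(=O)C/C=C(\C)CC[C@@H]1[C@@]2(C)CCC[C@@](C)(C(=O)O)[C@@H]2[C@@H](O)C[C@@]1(C)O | intermediate
31 | (13E)-6α,8α-dihydroxy-15-(2-hydroxy-3-methyl-5-oxo-2,5-dihydrofuran-2-yl)labd-13-en-18-oic acid, both C4' epimers | CC1=CC(=O)OC1(O)C/C=C(\C)CC[C@@H]1[C@@]2(C)CCC[C@@](C)(C(=O)O)[C@@H]2[C@@H](O)C[C@@]1(C)O | intermediate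
32 | (13E)-6α,8α-dihydroxy-15-[(Z)-3-methyl-5-oxofuran-2(5H)-ylidene]labd-13-en-18-oic acid | CC1=CC(=O)O/C1=C\C=C(/C)CC[C@@H]1[C@@]2(C)CCC[C@@](C)(C(=O)O)[C@@H]2[C@@H](O)C[C@@]1(C)O | target

**Count and risks**

Total steps: 17. Longest linear sequence: 14 (steps 1–10, then 14–17); the furan branch is steps 11–13.

Step 5 (C18 functionalisation). The primary C18 iodide may fail to close onto O6 at a neopentyl carbon, electrophilic iodine may attack the enolisable methyl ketone, or the alkoxy radical may be lost to other pathways before it abstracts H-18. The fallback is a Barton nitrite photolysis, which traps the C18 radical with NO, needs no displacement at C18 and no free iodine, and reaches the aldehyde level directly. It sets out from 6. NOCl in pyridine at −20 °C should give the 6α-nitrite ester F1. Irradiation at λ > 350 nm in benzene, followed by warming to isomerise the nitroso dimer, should give the C18 aldoxime with the 6α-hydroxyl restored, F2. NaNO2 in aqueous acetic acid should unmask the aldehyde, which closes to the 6α,18-lactol F3. Ag2CO3 on Celite in hot benzene should oxidise the lactol to lactone 10, where the route resumes; step 6 is then not needed.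

Step 17 (dehydration). Under acid the 6α-hydroxyl may close onto the free C18 acid, or the tertiary C8 alcohol may be lost by elimination before the hemiketal ionises, so that the window of usable acid strength becomes too narrow. The fallback masks the acid for the last stages and sets out from 27. Allyl bromide and KHCO3 in DMF should give the allyl ester of the silylfuran, F4. Photooxygenation as in step 16 should give the hydroxybutenolide allyl ester F5. With no free acid left to lactonise, p-TsOH in benzene can be applied more firmly to give the ylidene butenolide allyl ester F6. Pd(PPh3)4 with PhSiH3 as a non-nucleophilic allyl acceptor should then release the acid and arrive at 32.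

Step 4 (differentiating O6 and O8). The two hindered acetates may be cleaved at similar rates, or the keto alcohol may be acylated in its cyclic hemiketal form, so that the 8-monoacetate is not obtained cleanly. The fallback replaces kinetic differentiation by orthogonal protection and sets out from 4. TESCl and imidazole in DMF at 0 °C should silylate only the secondary 6-hydroxyl to give the 6-O-triethylsilyl ether F7. Ac2O with DMAP and Et3N should then acetylate the tertiary 8-hydroxyl to give the silyl ether acetate F8. AcOH/THF/H2O should remove the silyl group and return to 6.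

**Further compounds**

F1 | step 5 | 8α-acetoxy-13-oxo-14,15-dinorlabdan-6α-yl nitrite | CC(=O)CC[C@@H]1[C@@]2(C)CCCC(C)(C)[C@@H]2[C@@H](ON=O)C[C@@]1(C)OC(C)=O
F2 | step 5 | 8α-acetoxy-6α-hydroxy-13-oxo-14,15-dinorlabdan-18-al oxime | CC(=O)CC[C@@H]1[C@@]2(C)CCC[C@@](C)(C=NO)[C@@H]2[C@@H](O)C[C@@]1(C)OC(C)=O
F3 | step 5 | 8α-acetoxy-6α,18-epoxy-18-hydroxy-14,15-dinorlabdan-13-one (lactol, C18 epimers) | CC(=O)CC[C@@H]1[C@@]2(C)CCC[C@@](C)(C3O)[C@@H]2[C@@H](O3)C[C@@]1(C)OC(C)=O
F4 | step 17 | allyl (13E)-6α,8α-dihydroxy-15-[3-methyl-5-(trimethylsilyl)furan-2-yl]labd-13-en-18-oate | C[Si](C)(C)c3cc(C)c(o3)C/C=C(\C)CC[C@@H]1[C@@]2(C)CCC[C@@](C)(C(=O)OCC=C)[C@@H]2[C@@H](O)C[C@@]1(C)O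
F5 | step 17 | allyl (13E)-6α,8α-dihydroxy-15-(2-hydroxy-3-methyl-5-oxo-2,5-dihydrofuran-2-yl)labd-13-en-18-oate | CC1=CC(=O)OC1(O)C/C=C(\C)CC[C@@H]1[C@@]2(C)CCC[C@@](C)(C(=O)OCC=C)[C@@H]2[C@@H](O)C[C@@]1(C)O
F6 | step 17 | allyl (13E)-6α,8α-dihydroxy-15-[(Z)-3-methyl-5-oxofuran-2(5H)-ylidene]labd-13-en-18-oate | CC1=CC(=O)O/C1=C\C=C(/C)CC[C@@H]1[C@@]2(C)CCC[C@@](C)(C(=O)OCC=C)[C@@H]2[C@@H](O)C[C@@]1(C)O
F7 | step 4 | 8α-hydroxy-6α-(triethylsilyloxy)-14,15-dinorlabdan-13-one | CC(=O)CC[C@@H]1[C@@]2(C)CCCC(C)(C)[C@@H]2[C@@H](O[Si](CC)(CC)CC)C[C@@]1(C)O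
F8 | step 4 | 8α-acetoxy-6α-(triethylsilyloxy)-14,15-dinorlabdan-13-one | CC(=O)CC[C@@H]1[C@@]2(C)CCCC(C)(C)[C@@H]2[C@@H](O[Si](CC)(CC)CC)C[C@@]1(C)OC(C)=O
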